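The side chain is cut between the carbinol carbon that carries the methyl group and the mevalonate ester oxygen and the adjacent CH2, the third carbon out from C3 of the lactone ring. Because that carbinol carbon is acyloxy-substituted, it can be generated as an α-acyloxyalkyl radical from a 1-bromoethyl ester (both epimers), formed in the flask from silyl-protected (R)-mevalonic acid bromide and acetaldehyde. A chiral nickel hydride catalyst hydrometalates the terminal olefin of an (R)-3-allyl-5,8-bis(silyloxy)isochromanone and couples the primary alkylnickel with this radical, forging the C–C bond and setting the R carbinol centre stereoconvergently with the whole ester in place. Global desilylation follows.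

Key step: step 9

Assumption: the sense of induction of the nickel/bis(oxazoline) catalyst is assigned on a model 1-bromoethyl ester, and the ligand antipode that delivers the R ester is used.

Step 1
Reactants: 1 (R)-epichlorohydrin; 2 vinylmagnesium bromide
Product: 3 (R)-1-chloropent-4-en-2-ol
Conditions: 2 (1.2 equiv), CuI (10 mol %), THF, −78 → −30 °C; aq. NH4Cl
Reagents that add atoms: none
Why: Copper-catalysed Grignard opening of the epoxide at its unsubstituted carbon (SN2) leaves the chloride and the C–O stereocentre untouched, so the R configuration of 1 is carried over.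

Step 2
Reactants: 3 (R)-1-chloropent-4-en-2-ol
Product: 4 (R)-2-allyloxirane
Conditions: powdered NaOH, Et2O, rt; distillation
Reagents that add atoms: none
Why: Intramolecular Williamson etherification displaces the primary chloride and does not touch the stereocentre.

Step 3
Reactants: 5 2,5-dimethoxybenzoic acid
Product: 7 N,N-diethyl-2,5-dimethoxybenzamide, via acid chloride 6 (not isolated)
Conditions: (COCl)2, DMF (cat.), CH2Cl2, 0 °C → rt; then Et2NH (3 equiv), 0 °C
Reagents that add atoms: diethylamine, CCNCC
Why: Acid chloride amidation installs the tertiary amide that serves as directing group for the ortho-metalation.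

Step 4
Reactants: 7 N,N-diethyl-2,5-dimethoxybenzamide; 4 (R)-2-allyloxirane
Product: 10 (R)-3-allyl-5,8-dimethoxyisochroman-1-one, via aryllithium 8 (not isolated), via hydroxy amide 9 (not isolated)
Conditions: s-BuLi, TMEDA, THF, −78 °C; 4, then BF3·OEt2, −78 °C; aq. NH4Cl; crude, TsOH·H2O, toluene, 100 °C
Reagents that add atoms: none
Why: Directed ortho-metalation takes place at the only ring position flanked by the amide and a methoxy group, the aryllithium opens the BF3-activated epoxide at its CH2 terminus (SN2, stereocentre of 4 untouched), and acid-promoted lactonization with loss of diethylamine closes the δ-lactone.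

Step 5
Reactants: 10 (R)-3-allyl-5,8-dimethoxyisochroman-1-one
Product: 11 (R)-3-allyl-5,8-dihydroxyisochroman-1-one
Conditions: BBr3 (4 equiv), CH2Cl2, −78 → 0 °C; MeOH, then H2O
Reagents that add atoms: none
Why: Boron tribromide cleaves both aryl methyl ethers through aryloxyboranes at low temperature, where the terminal olefin, the lactone and the C3 stereocentre are expected to persist.

Step 6
Reactants: 11 (R)-3-allyl-5,8-dihydroxyisochroman-1-one
Product: 12 (R)-3-allyl-5,8-bis(tert-butyldimethylsilyloxy)isochroman-1-one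
Conditions: TBSCl (3 equiv), imidazole, DMF, rt → 40 °C, argon
Reagents that add atoms: tert-butyldimethylsilyl chloride, CC(C)(C)[Si](C)(C)Cl
Why: Silylation masks the acidic, oxidation-prone hydroquinone for the base- and silane-containing coupling and allows a single fluoride deprotection at the end.

Step 7
Reactants: 13 (R)-mevalonolactone
Product: 16 (R)-5-(tert-butyldimethylsilyloxy)-3-hydroxy-3-methylpentanoic acid, via potassium mevalonate 14 (not isolated), via silyl ester 15 (not isolated)
Conditions: KOH (1.05 equiv), MeOH/H2O, rt, evaporate to dryness; TBSCl (2.5 equiv), imidazole, DMF, rt; K2CO3, MeOH/THF/H2O, rt; aq. KHSO4 to pH 4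
Reagents that add atoms: potassium hydroxide, [K+].[OH-]; tert-butyldimethylsilyl chloride, CC(C)(C)[Si](C)(C)Cl
Why: Saponification opens the lactone, silylation caps the carboxylate and the primary hydroxyl (the tertiary hydroxyl is too hindered for TBSCl) so that relactonization is blocked, and carbonate methanolysis removes only the labile silyl ester, all without involving the quaternary stereocentre.

Step 8
Reactants: 16 (R)-5-(tert-butyldimethylsilyloxy)-3-hydroxy-3-methylpentanoic acid
Product: 18 (R)-5-(tert-butyldimethylsilyloxy)-3-methyl-3-(triethylsilyloxy)pentanoic acid, via triethylsilyl ester 17 (not isolated)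
Conditions: TESOTf (2.3 equiv), 2,6-lutidine, CH2Cl2, −78 → 0 °C; then MeOH/H2O, rt
Reagents that add atoms: triethylsilyl trifluoromethanesulfonate, CC[Si](CC)(CC)OS(=O)(=O)C(F)(F)F
Why: The silyl triflate silylates the tertiary alcohol and, transiently, the acid, and mild aqueous methanolysis of the silyl ester returns the free acid with both hydroxyls protected against acylation in the next step.

Step 9
Reactants: 18 (R)-5-(tert-butyldimethylsilyloxy)-3-methyl-3-(triethylsilyloxy)pentanoic acid; 19 acetaldehyde; 12 (R)-3-allyl-5,8-bis(tert-butyldimethylsilyloxy)isochroman-1-one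
Product: 22 (R)-5-[(R)-5,8-bis(tert-butyldimethylsilyloxy)-1-oxoisochroman-3-yl]pentan-2-yl (R)-5-(tert-butyldimethylsilyloxy)-3-methyl-3-(triethylsilyloxy)pentanoate, via acyl bromide 20 (not isolated), via 1-bromoethyl ester 21 (not isolated)
Conditions: 18, 1-bromo-N,N,2-trimethylprop-1-en-1-amine, CH2Cl2, 0 °C; 19, −20 °C → rt, no Lewis acid, evaporate; crude 21 (1.3 equiv) added to 12, NiBr2·DME (10 mol %), C2-symmetric isopropylidene-bridged bis(oxazoline) ligand (12 mol %), (EtO)3SiH, K3PO4·H2O, Et2O/DMA, 0 °C → rt
Reagents that add atoms: none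
Why: The acid bromide 20 adds across the C=O of acetaldehyde to give 21 as a mixture of both epimers at the bromine-bearing carbon; a bis(oxazoline)-ligated nickel hydride, formed from NiBr2, the silane and the phosphate, inserts the terminal olefin of 12 anti-Markovnikov to a primary alkylnickel, while bromine abstraction from 21 by low-valent nickel gives a planar α-acyloxyalkyl radical that is captured at nickel and released by C(sp3)–C(sp3) reductive elimination. The closest known reaction type is the nickel-catalysed enantioconvergent hydroalkylation of terminal olefins with racemic α-bromoalkyl esters, including its one-pot variant from aldehyde, acyl bromide, olefin and hydrosilane. No ring is closed. The new carbinol stereocentre is set by the chiral ligand on nickel at the radical-capture and reductive-elimination stage, so both epimers of 21 funnel into the R ester, and the stereocentres of 12 and 18 are too remote to interfere. The step needs anti-Markovnikov regioselectivity without chain walking, secured by the monosubstituted olefin and the bis(oxazoline) ligand, and chemoselective activation of the C–Br bond over the lactone, the ester and the silyl ethers, secured by the weak, radical-stabilised α-acyloxy C–Br bond.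

Step 10
Reactants: 22 (R)-5-[(R)-5,8-bis(tert-butyldimethylsilyloxy)-1-oxoisochroman-3-yl]pentan-2-yl (R)-5-(tert-butyldimethylsilyloxy)-3-methyl-3-(triethylsilyloxy)pentanoate
Product: 23 (R)-5-[(R)-5,8-dihydroxy-1-oxoisochroman-3-yl]pentan-2-yl (R)-3,5-dihydroxy-3-methylpentanoate
Conditions: TBAF/AcOH (1:1, excess), THF, 0 °C → rt, argon
Reagents that add atoms: none
Why: Buffered fluoride cleaves the two aryl silyl ethers, the primary silyl ether and the tertiary triethylsilyl ether, and the acetic acid buffer should keep alkoxide-triggered δ-lactonization of the mevalonate ester and oxidation of the hydroquinone in check.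

Compound list
1 | (R)-epichlorohydrin | ClC[C@H]1CO1 | starting material
2 | vinylmagnesium bromide | C=C[Mg]Br | starting material
3 | (R)-1-chloropent-4-en-2-ol | C=CC[C@@H](O)CCl | intermediate
4 | (R)-2-allyloxirane | C=CC[C@@H]1CO1 | intermediate
5 | 2,5-dimethoxybenzoic acid | COc1ccc(OC)c(C(=O)O)c1 | starting material
6 | 2,5-dimethoxybenzoyl chloride | COc1ccc(OC)c(C(=O)Cl)c1 | intermediate
7 | N,N-diethyl-2,5-dimethoxybenzamide | CCN(CC)C(=O)c1cc(OC)ccc1OC | intermediate
8 | 2-(diethylcarbamoyl)-3,6-dimethoxyphenyllithium | [Li]c1c(OC)ccc(OC)c1C(=O)N(CC)CC | intermediate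
9 | (R)-N,N-diethyl-2-(2-hydroxypent-4-en-1-yl)-3,6-dimethoxybenzamide | C=CC[C@@H](O)Cc1c(OC)ccc(OC)c1C(=O)N(CC)CC | intermediate
10 | (R)-3-allyl-5,8-dimethoxyisochroman-1-one | C=CC[C@@H]1Cc2c(OC)ccc(OC)c2C(=O)O1 | intermediate
11 | (R)-3-allyl-5,8-dihydroxyisochroman-1-one | C=CC[C@@H]1Cc2c(O)ccc(O)c2C(=O)O1 | intermediate
12 | (R)-3-allyl-5,8-bis(tert-butyldimethylsilyloxy)isochroman-1-one | C=CC[C@@H]1Cc2c(O[Si](C)(C)C(C)(C)C)ccc(O[Si](C)(C)C(C)(C)C)c2C(=O)O1 | intermediate
13 | (R)-mevalonolactone, (R)-4-hydroxy-4-methyltetrahydropyran-2-one | C[C@@]1(O)CCOC(=O)C1 | starting material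
14 | potassium (R)-3,5-dihydroxy-3-methylpentanoate | [K+].[O-]C(=O)C[C@](C)(O)CCO | intermediate
15 | tert-butyldimethylsilyl (R)-5-(tert-butyldimethylsilyloxy)-3-hydroxy-3-methylpentanoate | CC(C)(C)[Si](C)(C)OC(=O)C[C@](C)(O)CCO[Si](C)(C)C(C)(C)C | intermediate
16 | (R)-5-(tert-butyldimethylsilyloxy)-3-hydroxy-3-methylpentanoic acid | OC(=O)C[C@](C)(O)CCO[Si](C)(C)C(C)(C)C | intermediate
17 | triethylsilyl (R)-5-(tert-butyldimethylsilyloxy)-3-methyl-3-(triethylsilyloxy)pentanoate | CC[Si](CC)(CC)OC(=O)C[C@](C)(O[Si](CC)(CC)CC)CCO[Si](C)(C)C(C)(C)C | intermediate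
18 | (R)-5-(tert-butyldimethylsilyloxy)-3-methyl-3-(triethylsilyloxy)pentanoic acid | OC(=O)C[C@](C)(O[Si](CC)(CC)CC)CCO[Si](C)(C)C(C)(C)C | intermediate
19 | acetaldehyde | CC=O | starting material
20 | (R)-5-(tert-butyldimethylsilyloxy)-3-methyl-3-(triethylsilyloxy)pentanoyl bromide | BrC(=O)C[C@](C)(O[Si](CC)(CC)CC)CCO[Si](C)(C)C(C)(C)C | intermediate
21 | 1-bromoethyl (R)-5-(tert-butyldimethylsilyloxy)-3-methyl-3-(triethylsilyloxy)pentanoate, both epimers at the CHBr carbon | CC(Br)OC(=O)C[C@](C)(O[Si](CC)(CC)CC)CCO[Si](C)(C)C(C)(C)C | intermediate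
22 | (R)-5-[(R)-5,8-bis(tert-butyldimethylsilyloxy)-1-oxoisochroman-3-yl]pentan-2-yl (R)-5-(tert-butyldimethylsilyloxy)-3-methyl-3-(triethylsilyloxy)pentanoate | C[C@H](CCC[C@@H]1Cc2c(O[Si](C)(C)C(C)(C)C)ccc(O[Si](C)(C)C(C)(C)C)c2C(=O)O1)OC(=O)C[C@](C)(O[Si](CC)(CC)CC)CCO[Si](C)(C)C(C)(C)C | intermediate
23 | (R)-5-[(R)-5,8-dihydroxy-1-oxoisochroman-3-yl]pentan-2-yl (R)-3,5-dihydroxy-3-methylpentanoate | C[C@H](CCC[C@@H]1Cc2c(O)ccc(O)c2C(=O)O1)OC(=O)C[C@](C)(O)CCO | target

Total step count: 10.
Longest linear sequence: 7 steps (steps 1, 2, 4, 5, 6, 9, 10).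

Steps most likely to fail

Step 9. The coupling may suffer from reduction or elimination of the bromo ester, from lactonization of the acyl bromide through its silyloxy oxygen before acetaldehyde adds, or from weak facial discrimination at the small methyl-substituted radical. The fallback sets out from 12 and comes back at 22. Cross-metathesis of 12 with but-3-en-2-one (second-generation Hoveyda–Grubbs catalyst, CH2Cl2, 40 °C) should give (R,E)-5,8-bis(tert-butyldimethylsilyloxy)-3-(4-oxopent-2-en-1-yl)isochroman-1-one F1. Corey–Bakshi–Shibata reduction with the (S)-methyl oxazaborolidine and catecholborane (toluene, −78 °C) should give the allylic alcohol (R)-5,8-bis(tert-butyldimethylsilyloxy)-3-[(R,E)-4-hydroxypent-2-en-1-yl]isochroman-1-one F2, by analogy with aryl methyl ketones. Hydrogenation of the alkene (H2, PtO2, EtOAc) should give (R)-5,8-bis(tert-butyldimethylsilyloxy)-3-[(R)-4-hydroxypentyl]isochroman-1-one F3. Steglich esterification of F3 with acid 18 (DCC, DMAP, CH2Cl2) then gives 22.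

Step 4. The doubly ortho-substituted aryllithium may open the epoxide slowly, so that boron transmetalation or attack on the amide competes. The fallback sets out from 7 and comes back at 10. Ortho-lithiation of 7 as before, transmetalation with MgBr2·OEt2 and allylation with allyl bromide should give 2-allyl-N,N-diethyl-3,6-dimethoxybenzamide F4. Lemieux–Johnson cleavage (OsO4 cat., NaIO4, 2,6-lutidine, dioxane/H2O) should give N,N-diethyl-3,6-dimethoxy-2-(2-oxoethyl)benzamide F5. Brown allylation with the B-allyldiisopinocampheylborane antipode derived from (−)-α-pinene (Et2O, −78 °C; NaOH/H2O2) sets the carbinol centre by reagent control and should give hydroxy amide 9, which is lactonized with TsOH as in step 4 to rejoin the route at 10.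

Step 10. The long fluoride exposure that the aryl and primary silyl ethers need may allow δ-lactonization of the freed 5-hydroxy ester with loss of the side-chain alcohol, or air oxidation of the hydroquinone. The fallback sets out from 11 and comes back at 23. Benzylation of 11 (BnBr, K2CO3, DMF) should give (R)-3-allyl-5,8-bis(benzyloxy)isochroman-1-one F6. The coupling of step 9 with 18 and 19 should give (R)-5-[(R)-5,8-bis(benzyloxy)-1-oxoisochroman-3-yl]pentan-2-yl (R)-5-(tert-butyldimethylsilyloxy)-3-methyl-3-(triethylsilyloxy)pentanoate F7. Brief HF·pyridine/pyridine treatment (THF, 0 °C) removes only the two alkyl silyl ethers and should give (R)-5-[(R)-5,8-bis(benzyloxy)-1-oxoisochroman-3-yl]pentan-2-yl (R)-3,5-dihydroxy-3-methylpentanoate F8. Neutral hydrogenolysis (H2, Pd/C, EtOAc) then frees the hydroquinone and gives 23.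

Further compounds
F1 | step 9 | (R,E)-5,8-bis(tert-butyldimethylsilyloxy)-3-(4-oxopent-2-en-1-yl)isochroman-1-one | CC(=O)/C=C/C[C@@H]1Cc2c(O[Si](C)(C)C(C)(C)C)ccc(O[Si](C)(C)C(C)(C)C)c2C(=O)O1
F2 | step 9 | (R)-5,8-bis(tert-butyldimethylsilyloxy)-3-[(R,E)-4-hydroxypent-2-en-1-yl]isochroman-1-one | C[C@@H](O)/C=C/C[C@@H]1Cc2c(O[Si](C)(C)C(C)(C)C)ccc(O[Si](C)(C)C(C)(C)C)c2C(=O)O1
F3 | step 9 | (R)-5,8-bis(tert-butyldimethylsilyloxy)-3-[(R)-4-hydroxypentyl]isochroman-1-one | C[C@@H](O)CCC[C@@H]1Cc2c(O[Si](C)(C)C(C)(C)C)ccc(O[Si](C)(C)C(C)(C)C)c2C(=O)O1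
F4 | step 4 | 2-allyl-N,N-diethyl-3,6-dimethoxybenzamide | C=CCc1c(OC)ccc(OC)c1C(=O)N(CC)CC
F5 | step 4 | N,N-diethyl-3,6-dimethoxy-2-(2-oxoethyl)benzamide | O=CCc1c(OC)ccc(OC)c1C(=O)N(CC)CC
F6 | step 10 | (R)-3-allyl-5,8-bis(benzyloxy)isochroman-1-one | C=CC[C@@H]1Cc2c(OCc3ccccc3)ccc(OCc3ccccc3)c2C(=O)O1
F7 | step 10 | (R)-5-[(R)-5,8-bis(benzyloxy)-1-oxoisochroman-3-yl]pentan-2-yl (R)-5-(tert-butyldimethylsilyloxy)-3-methyl-3-(triethylsilyloxy)pentanoate | C[C@H](CCC[C@@H]1Cc2c(OCc3ccccc3)ccc(OCc3ccccc3)c2C(=O)O1)OC(=O)C[C@](C)(O[Si](CC)(CC)CC)CCO[Si](C)(C)C(C)(C)C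
F8 | step 10 | (R)-5-[(R)-5,8-bis(benzyloxy)-1-oxoisochroman-3-yl]pentan-2-yl (R)-3,5-dihydroxy-3-methylpentanoate | C[C@H](CCC[C@@H]1Cc2c(OCc3ccccc3)ccc(OCc3ccccc3)c2C(=O)O1)OC(=O)C[C@](C)(O)CCO
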